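Cuts: first the two ester C–O bonds (malonate on O15, senecioate on O18), then C13–C14 (C14 and C15 come from Meldrum's acid), then C8–O, C9–C10 and C4–C5, which one epoxy-polyene cyclization of oxidised (5E,9E)-farnesylacetone makes together.
Forward: terminal allylic oxidation and asymmetric epoxidation; one cascade closes ring A, ring B and a temporary dihydropyran (C8–O–C13); the initiating 3-OH is removed; the enol ether C12=C13 is opened through C12 selenation to the 8-hydroxy (11E)-enone, which is turned into the C11=C12–C13=C16 diene.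
Key event: a chiral Pd–H places H on C16 (the future C13 methyl) and Meldrum's acid on C13 of the C11–C13 allyl, so C13–C14 and the C13 stereocentre form together; C11=C12, the benzyl group and the extra carboxyl are helpers, removed by hydrogenation and decarboxylation.
Enabling feature: the tertiary C8 oxygen is 1,5 to C13, so the C13 ketone closes a six-membered C8–O–C13 enol ether that gives regiospecific entry to the C11–C13 allyl system; C11 hangs on ring-B carbon C9 between quaternary C10 and fully substituted C8, so only the methyl-bearing allyl terminus C13 is open to attack.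
Stereochemistry: the (2R,3R)-oxirane from D-(−)-tartrate epoxidation is relayed to C4, C5, C10, C9 and C8 by the chair–chair anti additions of the cyclization; C13 comes from the chiral phosphinooxazoline–Pd catalyst.
End game: O15 is silylated, O18 is freed in the hydrogenation and senecioylated, O15 is freed and opens Meldrum's acid to the free half malonate; the tertiary 8-OH is never protected.

Key step: step 10

Remark (assumption): (5E,9E)-farnesylacetone of high isomeric purity is taken as purchasable; otherwise it is made from (2E,6E)-farnesyl bromide and ethyl acetoacetate by alkylation and decarboxylation.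
Remark (names): labdane numbering is used (C18 = equatorial CH2O on C4, C16 = methyl on C13, C17 = methyl on C8); all ring compounds have the ent-labdane ring configuration 4S,5S,8S,9S,10R of the target.

Step 1
Reactants: 1 (5E,9E)-6,10,14-trimethylpentadeca-5,9,13-trien-2-one
Product: 2 (5E,9E,13E)-15-hydroxy-6,10,14-trimethylpentadeca-5,9,13-trien-2-one
Conditions: SeO2 (cat.), t-BuOOH, salicylic acid (cat.), CH2Cl2, rt
Reagents that add atoms: tert-butyl hydroperoxide, CC(C)(C)OO
Why: Catalytic SeO2/t-BuOOH allylic oxidation (ene reaction, then [2,3]-sigmatropic shift) should hydroxylate the (E)-methyl group of the terminal, most electron-rich trisubstituted alkene and so install the future C18 oxygen, the methyl ketone being inert at room temperature.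

Step 2
Reactants: 2 (5E,9E,13E)-15-hydroxy-6,10,14-trimethylpentadeca-5,9,13-trien-2-one
Product: 3 (5E,9E)-12-[(2R,3R)-3-(hydroxymethyl)-3-methyloxiran-2-yl]-6,10-dimethyldodeca-5,9-dien-2-one
Conditions: Ti(OiPr)4 (cat.), D-(−)-diethyl tartrate (cat.), t-BuOOH, 4 Å MS, CH2Cl2, −20 °C
Reagents that add atoms: tert-butyl hydroperoxide, CC(C)(C)OO
Why: Sharpless asymmetric epoxidation; the D-(−)-tartrate–titanium catalyst delivers oxygen to one face of the allylic alcohol only (reagent control) and should give the (2R,3R)-oxirane, which fixes the absolute configuration of the whole ring system, while the isolated alkenes and the ketone are not touched.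

Step 3
Reactants: 3 (5E,9E)-12-[(2R,3R)-3-(hydroxymethyl)-3-methyloxiran-2-yl]-6,10-dimethyldodeca-5,9-dien-2-one
Product: 4 (5E,9E)-12-[(2R,3R)-3-(benzyloxymethyl)-3-methyloxiran-2-yl]-6,10-dimethyldodeca-5,9-dien-2-one
Conditions: BnBr, Ag2O, Bu4NI (cat.), CH2Cl2, rt
Reagents that add atoms: benzyl bromide, BrCc1ccccc1
Why: Silver(I) oxide-mediated Williamson benzylation is neutral enough to spare the oxirane and to avoid enolisation of the methyl ketone, and the benzyl ether masks O18 as a group that cannot participate in the cyclization as an acyl group would.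

Step 4
Reactants: 4 (5E,9E)-12-[(2R,3R)-3-(benzyloxymethyl)-3-methyloxiran-2-yl]-6,10-dimethyldodeca-5,9-dien-2-one
Product: 5 (3R,4S,5S,8S,9S,10R)-18-benzyloxy-8,13-epoxy-14,15-dinorlabd-12-en-3-ol
Conditions: BF3·OEt2 (0.3 equiv), CH2Cl2, −78 °C; Et3N quench
Reagents that add atoms: none
Why: Lewis acid-promoted epoxide-initiated cation–olefin (polyene) bicyclization terminated by the ketone oxygen: C5 of the C5=C10 alkene opens the activated oxirane at its tertiary carbon C4 with inversion (6-endo, former E-substituent CH2OBn equatorial), C9 adds to C10 through a chair–chair array of the two E alkenes, the carbonyl oxygen captures C8 anti to the new C9–C10 bond (equatorial C8–O), and loss of H-12 from the oxocarbenium ion leaves the dihydropyran enol ether, so that the oxirane configuration alone dictates C4, C5, C10, C9 and C8.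

Step 5
Reactants: 5 (3R,4S,5S,8S,9S,10R)-18-benzyloxy-8,13-epoxy-14,15-dinorlabd-12-en-3-ol
Product: 6 O-[(3R,4S,5S,8S,9S,10R)-18-benzyloxy-8,13-epoxy-14,15-dinorlabd-12-en-3-yl] O-phenyl thiocarbonate
Conditions: PhOC(S)Cl, pyridine, DMAP (cat.), CH2Cl2, rt
Reagents that add atoms: O-phenyl chlorothionoformate, ClC(=S)Oc1ccccc1
Why: Acylation of the equatorial secondary 3-OH, the only free hydroxyl at this stage, gives the thionocarbonate needed for a Barton–McCombie deoxygenation.

Step 6
Reactants: 6 O-[(3R,4S,5S,8S,9S,10R)-18-benzyloxy-8,13-epoxy-14,15-dinorlabd-12-en-3-yl] O-phenyl thiocarbonate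
Product: 7 (4S,5S,8S,9S,10R)-18-benzyloxy-8,13-epoxy-14,15-dinorlabd-12-ene
Conditions: Bu3SnH, AIBN (cat.), toluene, 100 °C
Reagents that add atoms: none
Why: Barton–McCombie radical deoxygenation: the stannyl radical adds to C=S, β-scission gives the secondary C3 radical and the tin hydride reduces it, which removes the oxygen that served only to start the cyclization; the enol ether and the benzyl ether are inert to these conditions.

Step 7
Reactants: 7 (4S,5S,8S,9S,10R)-18-benzyloxy-8,13-epoxy-14,15-dinorlabd-12-ene
Product: 10 (4S,5S,8S,9S,10R,11E)-18-benzyloxy-8-hydroxy-14,15-dinorlabd-11-en-13-one, via 12-phenylselanyl ketone 8 (not isolated), via selenoxide 9 (not isolated)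
Conditions: PhSeCl, CH2Cl2, −78 °C; H2O; then 30% H2O2, pyridine, 0 °C to rt
Reagents that add atoms: water, O (phenylselanyl chloride, Cl[Se]c1ccccc1, and hydrogen peroxide, OO, add Se and O only to the intermediates 8 and 9)
Why: Electrophilic selenenylation of the enol ether puts selenium regiospecifically on its β-carbon C12, hydrolysis of the resulting α-chloro ether opens the temporary pyran to the 8-hydroxy 13-ketone, and the selenoxide syn-elimination can run only toward C11 and should give the (E)-enone.

Step 8
Reactants: 10 (4S,5S,8S,9S,10R,11E)-18-benzyloxy-8-hydroxy-14,15-dinorlabd-11-en-13-one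
Product: 11 N-tosylhydrazone of (4S,5S,8S,9S,10R,11E)-18-benzyloxy-8-hydroxy-14,15-dinorlabd-11-en-13-one
Conditions: TsNHNH2, MeOH, rt
Reagents that add atoms: 4-methylbenzenesulfonohydrazide, Cc1ccc(cc1)S(=O)(=O)NN
Why: Condensation of the methyl enone with tosylhydrazide at room temperature without acid gives the tosylhydrazone required for the Shapiro reaction, and the tertiary alcohol does not interfere.

Step 9
Reactants: 11 N-tosylhydrazone of (4S,5S,8S,9S,10R,11E)-18-benzyloxy-8-hydroxy-14,15-dinorlabd-11-en-13-one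
Product: 13 (4S,5S,8S,9S,10R,11E)-18-benzyloxy-14,15-dinorlabda-11,13(16)-dien-8-ol, via C13 vinyllithium 12 (not isolated)
Conditions: LDA (3.5 equiv), THF, −78 °C to rt; H2O
Reagents that add atoms: none
Why: Shapiro reaction: after removal of the OH and NH protons the base deprotonates the α′-methyl group C16, loss of sulfinate and N2 gives the C13 vinyllithium, and protonation should deliver the (11E)-1,3-diene in which the former carbonyl carbon C13 is a CH and C16 is a terminal CH2.

Step 10
Reactants: 13 (4S,5S,8S,9S,10R,11E)-18-benzyloxy-14,15-dinorlabda-11,13(16)-dien-8-ol; 14 2,2-dimethyl-1,3-dioxane-4,6-dione (Meldrum's acid)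
Product: 15 5-[(4S,5S,8S,9S,10R,11E,13S)-18-benzyloxy-8-hydroxy-14,15-dinorlabd-11-en-13-yl]-2,2-dimethyl-1,3-dioxane-4,6-dione
Conditions: cationic (η3-allyl)Pd[(S)-t-Bu-PHOX-type ligand with electron-poor P-aryl groups] complex (5 mol %), Et3N (cat.), Meldrum's acid in threefold excess, CH2Cl2, rt
Reagents that add atoms: none
Why: A Pd–H species, formed from Pd(0) and the triethylammonium salt of Meldrum's acid, adds reversibly to the diene with H going to C16 and gives a syn,syn-π-allyl complex over C11–C12–C13, which the Meldrum's acid enolate attacks at C13 on the face opposite to palladium. The closest known reaction type is the Pd–phosphinooxazoline-catalysed enantioselective hydroalkylation of acyclic 1,3-dienes with Meldrum's acid and related activated C–H acids, a Tsuji–Trost allylation entered from a diene. No ring is closed. The new stereocentre C13 is set by the chiral ligand (catalyst control), because the diastereomeric π-allyl complexes interconvert through the diene and the C–C bond-forming attack decides the configuration; the ligand enantiomer is the one that gives 13S, and the antipodal ligand is taken if a model diene shows the opposite sense. The step needs attack at C13 and not at C11, a single alkylation of the C–H acid, and no capture of the allyl complex by the free 8-OH. C11 is bonded to ring carbon C9, which lies between quaternary C10 and fully substituted C8, so the methyl-bearing terminus C13 is the only accessible one; the excess of Meldrum's acid suppresses double alkylation, and closure of 8-OH onto the syn,syn-allyl would need a cis alkene in a six-membered ring.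

Step 11
Reactants: 15 5-[(4S,5S,8S,9S,10R,11E,13S)-18-benzyloxy-8-hydroxy-14,15-dinorlabd-11-en-13-yl]-2,2-dimethyl-1,3-dioxane-4,6-dione
Product: 17 ethyl (4S,5S,8S,9S,10R,11E,13R)-18-benzyloxy-8-hydroxylabd-11-en-15-oate, via malonic half ester 16 (not isolated)
Conditions: EtOH/pyridine, Cu powder (cat.), reflux
Reagents that add atoms: ethanol, CCO
Why: Ethanolysis of the Meldrum's acid ring releases acetone and gives the malonic half ester, which decarboxylates under the conditions to the ethyl ester (decarboxylative esterification); C13 is not acidic and keeps its configuration, and the descriptor changes to 13R only because the CIP priorities change.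

Step 12
Reactants: 17 ethyl (4S,5S,8S,9S,10R,11E,13R)-18-benzyloxy-8-hydroxylabd-11-en-15-oate
Product: 18 (4S,5S,8S,9S,10R,11E,13R)-18-benzyloxylabd-11-ene-8,15-diol
Conditions: LiAlH4, THF, 0 °C to rt
Reagents that add atoms: none
Why: Hydride reduction of the ester with LiAlH4 gives the primary C15 alcohol, while the isolated alkene, the benzyl ether and the tertiary alcohol are unaffected.

Step 13
Reactants: 18 (4S,5S,8S,9S,10R,11E,13R)-18-benzyloxylabd-11-ene-8,15-diol
Product: 19 (4S,5S,8S,9S,10R,11E,13R)-18-benzyloxy-15-(tert-butyldimethylsilyloxy)labd-11-en-8-ol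
Conditions: TBSCl, imidazole, CH2Cl2, 0 °C
Reagents that add atoms: tert-butyldimethylsilyl chloride, CC(C)(C)[Si](C)(C)Cl
Why: Silylation with TBSCl/imidazole should take place only at the primary C15 hydroxyl, because the tertiary 8-OH is too hindered, so that O15 is masked before O18 is unveiled.

Step 14
Reactants: 19 (4S,5S,8S,9S,10R,11E,13R)-18-benzyloxy-15-(tert-butyldimethylsilyloxy)labd-11-en-8-ol
Product: 20 (4S,5S,8S,9S,10R,13S)-15-(tert-butyldimethylsilyloxy)labdane-8,18-diol
Conditions: H2 (1 atm), 10% Pd/C, EtOAc, rt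
Reagents that add atoms: none
Why: Heterogeneous catalytic hydrogenation saturates the C11=C12 alkene, the relic of the diene handle, and hydrogenolyses the benzyl ether in the same operation before the unsaturated ester is introduced; C13 is untouched and EtOAc as solvent keeps the silyl ether intact.

Step 15
Reactants: 20 (4S,5S,8S,9S,10R,13S)-15-(tert-butyldimethylsilyloxy)labdane-8,18-diol; 21 3-methylbut-2-enoyl chloride (senecioyl chloride)
Product: 22 (4S,5S,8S,9S,10R,13S)-15-(tert-butyldimethylsilyloxy)-8-hydroxylabdan-18-yl 3-methylbut-2-enoate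
Conditions: pyridine, DMAP (cat.), CH2Cl2, 0 °C to rt
Reagents that add atoms: none
Why: DMAP-catalysed acylation of the primary neopentyl C18 hydroxyl with the acid chloride should leave the tertiary 8-OH untouched, and pyridine as a weak base limits deconjugation of the acyl chloride through its vinylketene.

Step 16
Reactants: 22 (4S,5S,8S,9S,10R,13S)-15-(tert-butyldimethylsilyloxy)-8-hydroxylabdan-18-yl 3-methylbut-2-enoate
Product: 23 (4S,5S,8S,9S,10R,13S)-8,15-dihydroxylabdan-18-yl 3-methylbut-2-enoate
Conditions: HF·pyridine, pyridine/THF, 0 °C to rt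
Reagents that add atoms: none
Why: Fluoride-mediated cleavage of the primary silyl ether under buffered, non-basic conditions frees O15 without ester migration, enoate isomerisation or loss of the tertiary alcohol.

Step 17
Reactants: 23 (4S,5S,8S,9S,10R,13S)-8,15-dihydroxylabdan-18-yl 3-methylbut-2-enoate; 14 2,2-dimethyl-1,3-dioxane-4,6-dione (Meldrum's acid)
Product: 24 3-{[(4S,5S,8S,9S,10R,13S)-8-hydroxy-18-(3-methylbut-2-enoyloxy)labdan-15-yl]oxy}-3-oxopropanoic acid
Conditions: Meldrum's acid in slight excess, toluene, 90 °C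
Reagents that add atoms: none
Why: Alcoholysis of Meldrum's acid by the primary C15 alcohol (acyl substitution with loss of acetone) gives the free malonic half ester directly and needs no protecting group on the acid; the hindered tertiary 8-OH should not compete and the temperature is kept below that at which the half ester decarboxylates.

Compound list
1 | (5E,9E)-6,10,14-trimethylpentadeca-5,9,13-trien-2-one ((E,E)-farnesylacetone) | CC(C)=CCC/C(C)=C/CC/C(C)=C/CCC(C)=O | starting material
2 | (5E,9E,13E)-15-hydroxy-6,10,14-trimethylpentadeca-5,9,13-trien-2-one | OC/C(C)=C/CC/C(C)=C/CC/C(C)=C/CCC(C)=O | intermediate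
3 | (5E,9E)-12-[(2R,3R)-3-(hydroxymethyl)-3-methyloxiran-2-yl]-6,10-dimethyldodeca-5,9-dien-2-one | OC[C@@]1(C)O[C@@H]1CC/C(C)=C/CC/C(C)=C/CCC(C)=O | intermediate
4 | (5E,9E)-12-[(2R,3R)-3-(benzyloxymethyl)-3-methyloxiran-2-yl]-6,10-dimethyldodeca-5,9-dien-2-one | c2ccccc2COC[C@@]1(C)O[C@@H]1CC/C(C)=C/CC/C(C)=C/CCC(C)=O | intermediate
5 | (3R,4S,5S,8S,9S,10R)-18-benzyloxy-8,13-epoxy-14,15-dinorlabd-12-en-3-ol (trans-decalin fused to a dihydropyran enol ether; 3-OH and CH2OBn equatorial) | c4ccccc4COC[C@@]1(C)[C@H](O)CC[C@]2(C)[C@@H]1CC[C@]3(C)OC(C)=CC[C@H]32 | intermediate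
6 | O-[(3R,4S,5S,8S,9S,10R)-18-benzyloxy-8,13-epoxy-14,15-dinorlabd-12-en-3-yl] O-phenyl thiocarbonate | c4ccccc4COC[C@@]1(C)[C@H](OC(=S)Oc5ccccc5)CC[C@]2(C)[C@@H]1CC[C@]3(C)OC(C)=CC[C@H]32 | intermediate
7 | (4S,5S,8S,9S,10R)-18-benzyloxy-8,13-epoxy-14,15-dinorlabd-12-ene | c4ccccc4COC[C@@]1(C)CCC[C@]2(C)[C@@H]1CC[C@]3(C)OC(C)=CC[C@H]32 | intermediate
8 | (4S,5S,8S,9S,10R)-18-benzyloxy-8-hydroxy-12-(phenylselanyl)-14,15-dinorlabdan-13-one (C12 epimers) | c4ccccc4COC[C@@]1(C)CCC[C@]2(C)[C@@H]1CC[C@](C)(O)[C@H]2CC([Se]c3ccccc3)C(C)=O | intermediate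
9 | (4S,5S,8S,9S,10R)-18-benzyloxy-8-hydroxy-12-(phenylseleninyl)-14,15-dinorlabdan-13-one (selenoxide) | c4ccccc4COC[C@@]1(C)CCC[C@]2(C)[C@@H]1CC[C@](C)(O)[C@H]2CC([Se](=O)c3ccccc3)C(C)=O | intermediate
10 | (4S,5S,8S,9S,10R,11E)-18-benzyloxy-8-hydroxy-14,15-dinorlabd-11-en-13-one | c4ccccc4COC[C@@]1(C)CCC[C@]2(C)[C@@H]1CC[C@](C)(O)[C@H]2/C=C/C(C)=O | intermediate
11 | N-tosylhydrazone of 10 | c4ccccc4COC[C@@]1(C)CCC[C@]2(C)[C@@H]1CC[C@](C)(O)[C@H]2/C=C/C(C)=NNS(=O)(=O)c3ccc(C)cc3 | intermediate
12 | (11E)-18-benzyloxy-13-lithio-14,15-dinorlabda-11,13(16)-dien-8-ol lithium alkoxide | c4ccccc4COC[C@@]1(C)CCC[C@]2(C)[C@@H]1CC[C@](C)(O[Li])[C@H]2/C=C/C([Li])=C | intermediate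
13 | (4S,5S,8S,9S,10R,11E)-18-benzyloxy-14,15-dinorlabda-11,13(16)-dien-8-ol | c4ccccc4COC[C@@]1(C)CCC[C@]2(C)[C@@H]1CC[C@](C)(O)[C@H]2/C=C/C=C | intermediate
14 | 2,2-dimethyl-1,3-dioxane-4,6-dione (Meldrum's acid) | CC1(C)OC(=O)CC(=O)O1 | starting material
15 | 5-[(4S,5S,8S,9S,10R,11E,13S)-18-benzyloxy-8-hydroxy-14,15-dinorlabd-11-en-13-yl]-2,2-dimethyl-1,3-dioxane-4,6-dione | c4ccccc4COC[C@@]1(C)CCC[C@]2(C)[C@@H]1CC[C@](C)(O)[C@H]2/C=C/[C@H](C)C3C(=O)OC(C)(C)OC3=O | intermediate
16 | 2-[(11E,13S)-18-benzyloxy-8-hydroxy-14,15-dinorlabd-11-en-13-yl]malonic acid monoethyl ester | c4ccccc4COC[C@@]1(C)CCC[C@]2(C)[C@@H]1CC[C@](C)(O)[C@H]2/C=C/[C@H](C)C(C(=O)O)C(=O)OCC | intermediate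
17 | ethyl (4S,5S,8S,9S,10R,11E,13R)-18-benzyloxy-8-hydroxylabd-11-en-15-oate | c4ccccc4COC[C@@]1(C)CCC[C@]2(C)[C@@H]1CC[C@](C)(O)[C@H]2/C=C/[C@H](C)CC(=O)OCC | intermediate
18 | (4S,5S,8S,9S,10R,11E,13R)-18-benzyloxylabd-11-ene-8,15-diol | c4ccccc4COC[C@@]1(C)CCC[C@]2(C)[C@@H]1CC[C@](C)(O)[C@H]2/C=C/[C@H](C)CCO | intermediate
19 | (4S,5S,8S,9S,10R,11E,13R)-18-benzyloxy-15-(tert-butyldimethylsilyloxy)labd-11-en-8-ol | c4ccccc4COC[C@@]1(C)CCC[C@]2(C)[C@@H]1CC[C@](C)(O)[C@H]2/C=C/[C@H](C)CCO[Si](C)(C)C(C)(C)C | intermediate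
20 | (4S,5S,8S,9S,10R,13S)-15-(tert-butyldimethylsilyloxy)labdane-8,18-diol | OC[C@@]1(C)CCC[C@]2(C)[C@@H]1CC[C@](C)(O)[C@H]2CC[C@H](C)CCO[Si](C)(C)C(C)(C)C | intermediate
21 | 3-methylbut-2-enoyl chloride (senecioyl chloride) | CC(C)=CC(=O)Cl | starting material
22 | (4S,5S,8S,9S,10R,13S)-15-(tert-butyldimethylsilyloxy)-8-hydroxylabdan-18-yl 3-methylbut-2-enoate | CC(C)=CC(=O)OC[C@@]1(C)CCC[C@]2(C)[C@@H]1CC[C@](C)(O)[C@H]2CC[C@H](C)CCO[Si](C)(C)C(C)(C)C | intermediate
23 | (4S,5S,8S,9S,10R,13S)-8,15-dihydroxylabdan-18-yl 3-methylbut-2-enoate | CC(C)=CC(=O)OC[C@@]1(C)CCC[C@]2(C)[C@@H]1CC[C@](C)(O)[C@H]2CC[C@H](C)CCO | intermediate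
24 | 3-{[(4S,5S,8S,9S,10R,13S)-8-hydroxy-18-(3-methylbut-2-enoyloxy)labdan-15-yl]oxy}-3-oxopropanoic acid | CC(C)=CC(=O)OC[C@@]1(C)CCC[C@]2(C)[C@@H]1CC[C@](C)(O)[C@H]2CC[C@H](C)CCOC(=O)CC(=O)O | target

Total step count: 17. Longest linear sequence: 17 steps (from 1).

Steps most likely to fail

Step 4. The benzyloxymethyl group withdraws electron density from C4, so the oxirane may open at the secondary carbon C3 with closure of a five-membered ring, or the cascade may stop by proton loss before the carbonyl oxygen has captured C8. The fallback replaces the cationic initiation by a radical one. It sets out from 4: titanocene(III) chloride (Cp2TiCl2, Mn dust, THF, rt) opens the oxirane homolytically to the tertiary C4 radical, two 6-endo radical additions close rings A and B, and trapping by Ti(III) with β-hydride elimination should end in the exocyclic C8=C17 alkene of the bicyclic hydroxy ketone (3R)-18-benzyloxy-3-hydroxy-14,15-dinorlabd-8(17)-en-13-one F1. In the chair transition state the larger benzyloxymethyl group on the planar C4 radical should again become equatorial. Catalytic p-TsOH in CH2Cl2 then protonates the 8(17)-alkene and the side-chain carbonyl oxygen closes the pyran at C8 (Markovnikov), which comes back to the route at 5.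

Step 10. Facial discrimination at the π-allyl stage may be poor if the chiral catalyst and the bulky chiral decalin are mismatched, and hydropalladation of the hindered diene may be slow enough for diene oligomerisation to compete. The fallback sets the stereocentre by a reagent-controlled reduction and then transfers it. It sets out from enone 10 (steps 8 and 9 are then not needed): CBS reduction ((R)-Me-CBS, BH3·SMe2, THF, −40 °C) should give the (11E,13S)-allylic alcohol F2, and methyl chloroformate/pyridine gives its methyl carbonate F3. A Tsuji–Trost alkylation (Pd(PPh3)4, dimethyl malonate, THF, rt) then replaces the carbonate by the malonate with overall retention (two inversions) at the less hindered, methyl-bearing terminus C13 and gives the dimethyl (11E,13S)-malonate F4. Krapcho demethoxycarbonylation (LiCl, wet DMSO, 150 °C) gives the methyl (11E,13R)-labd-11-en-15-oate F5, and LiAlH4 reduction comes back to the route at 18.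

Step 9. The strong base may remove H-9 (the vinylogous α-position) or fragment the lithium 8-alkoxide in a vinylogous retro-aldol reaction instead of deprotonating the C16 methyl group. The fallback reaches the diene without a strong base. It sets out from enone 10: Luche reduction (NaBH4, CeCl3·7H2O, MeOH, 0 °C) gives the allylic alcohol (11E)-18-benzyloxy-14,15-dinorlabd-11-ene-8,13-diol F6 as a mixture of C13 epimers, and methyl chloroformate/pyridine gives its 13-(methyl carbonate) F7. Pd-catalysed 1,4-elimination (Pd(OAc)2, PPh3, dioxane, reflux; ionisation to the π-allyl complex, then β-hydride loss from the C16 methyl group) comes back to the route at diene 13.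

Further compounds
F1 | step 4 | (3R)-18-benzyloxy-3-hydroxy-14,15-dinorlabd-8(17)-en-13-one (ring configuration as in 5) | c4ccccc4COC[C@@]1(C)[C@H](O)CC[C@]2(C)[C@@H]1CCC(=C)[C@H]2CCC(C)=O
F2 | step 10 | (11E,13S)-18-benzyloxy-14,15-dinorlabd-11-ene-8,13-diol | c4ccccc4COC[C@@]1(C)CCC[C@]2(C)[C@@H]1CC[C@](C)(O)[C@H]2/C=C/[C@H](C)O
F3 | step 10 | (11E,13S)-18-benzyloxy-8-hydroxy-14,15-dinorlabd-11-en-13-yl methyl carbonate | c4ccccc4COC[C@@]1(C)CCC[C@]2(C)[C@@H]1CC[C@](C)(O)[C@H]2/C=C/[C@H](C)OC(=O)OC
F4 | step 10 | dimethyl 2-[(11E,13S)-18-benzyloxy-8-hydroxy-14,15-dinorlabd-11-en-13-yl]malonate | c4ccccc4COC[C@@]1(C)CCC[C@]2(C)[C@@H]1CC[C@](C)(O)[C@H]2/C=C/[C@H](C)C(C(=O)OC)C(=O)OC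
F5 | step 10 | methyl (11E,13R)-18-benzyloxy-8-hydroxylabd-11-en-15-oate | c4ccccc4COC[C@@]1(C)CCC[C@]2(C)[C@@H]1CC[C@](C)(O)[C@H]2/C=C/[C@H](C)CC(=O)OC
F6 | step 9 | (11E)-18-benzyloxy-14,15-dinorlabd-11-ene-8,13-diol (C13 epimers) | c4ccccc4COC[C@@]1(C)CCC[C@]2(C)[C@@H]1CC[C@](C)(O)[C@H]2/C=C/C(C)O
F7 | step 9 | (11E)-18-benzyloxy-8-hydroxy-14,15-dinorlabd-11-en-13-yl methyl carbonate (C13 epimers) | c4ccccc4COC[C@@]1(C)CCC[C@]2(C)[C@@H]1CC[C@](C)(O)[C@H]2/C=C/C(C)OC(=O)OC
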